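(The constants were chosen freely, and the outcome is calculated.)

Three flasks stand in their baths.

| flask | starting material | temperature | time |
|---|---|---|---|
| green | 1.4 M | 0 °C | 5.0 h |
| ochre | 1.4 M | −20 °C | 5.0 h |
| blue | 1.4 M | −40 °C | 5.0 h |

    starting material + target ⇌ idle adduct, settled at all times (K1 = 0.71 /M, ΔH1 = −25.0 kJ/mol)
    target ⇌ isomer of the product (K2 = 0.22, k2 = 0.13 /h, Ea2 = 84.0 kJ/mol, ΔH2 = −55.0 kJ/mol)
    starting material ⇌ target (K3 = 11, k3 = 0.062 /h, Ea3 = 85.0 kJ/mol, ΔH3 = −15.0 kJ/mol)
    starting material ⇌ dormant form (K4 = 7.5, k4 = 0.064 /h, Ea4 = 92.0 kJ/mol, ΔH4 = −86.0 kJ/mol)
    isomer of the product ⇌ starting material (k5 = 0.083 /h, Ea5 = 82.0 kJ/mol)
    (constants at −20 °C)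

- in percentages every species weighs as the starting material in it: one idle adduct counts as two
- for target the idle adduct is counted in
- constants are those at −20 °C; use the activation energies and enthalpies for any other temperature
- in an amount of target, one idle adduct counts as one target

* the best flask by amount of target, in percent of the starting material charged; "all alike" if 1.5 percentage points covers them all (green / ochre / blue / all alike)
* amount of target at the end, in percent of the starting material charged, green
* amount of target at the end, in percent of the starting material charged, ochre
* amount of target at the end, in percent of the starting material charged, blue

For the next shift: each flask began with c(starting material) = 1.4 M. At the ochre temperature, starting material goes directly to target with 0.062 /h. It also enters the isomer of the product, by the reverse of the step from isomer to starting material, with 0.201 /h, which is faster. The barrier of that entry, 12.0 kJ/mol, is lower than the 85.0 kJ/mol of the direct step, so cooling slows the entry far less. The question for each bath is therefore whether the isomer gets out again.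

By my own reckoning, the way back from isomer to target has the constant 0.591 /h in ochre. Over 5.0 h that gives 4.26, the exit count: the time allowed divided by the half-life of the isomer on its way back to target.

The barrier of this way back is 139 kJ/mol, so the count climbs to 537 in green and drops to 0.0148 in blue.

Expect green under thermodynamic control, with the isomer passed on. Expect ochre in between: its count stands above one, but starting material is still feeding the isomer. Expect blue under kinetic control, with the isomer held. Leave each bath at its set temperature, as the questions are asked there. The count gives an order, green first, and no percentages.

The forecast gives the same order, with green best: 78% (75% to 80%) for green, 44% (37% to 50%) for ochre and 1% (0.7% to 1.4%) for blue. It holds that in blue “the direct route to target is nearly frozen while the route to the isomer stays comparatively open”.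

The flasks give 78.0% for green, 42.6% for ochre and 0.969% for blue, so green is best and each value lies inside the forecast's range.

Blue stands low partly because of the time allowed, though this is not the main reason: left until 50.0 h, blue reaches 8.66% target against 0.969%, and that gain of 7.7 percentage points is 7.8% of what is missing. Over that longer time the exit count of blue is 0.148, still below one, and the flask then holds 87.3% isomer, more than its target.

On the ochre charge at −45 °C, the exit count is 0.00307, far below one, so the isomer should stay put. That flask ends with 41.3% isomer and 0.334% target.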